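**Retrosynthetic overview**

1. Labels: the upper chroman is O1–C2–C3–C4 fused to ring A, with ring B on C3 and ring C (C1c–C6c) on C4; the lower chroman (primed) is bound through C3′ to C6c. The strategy rests on ring C: the adjacent atoms C1c and C6c both carry carbon (C4 and C3′), C2c next to C1c carries OMe and C4c carries OH. This is the pattern left when a 3-methoxyaryne is inserted into a C–C bond.
2. Target ⇒ (debenzylation, deoxygenation at C2) chroman-2-ol ⇒ formal [4+2] of the ring A ortho-quinone methide (exocyclic C4) with the enamine of the ring B acetaldehyde. This forms C3–C4 and O1–C2 and sets C3 and C4; the upper pyran ring is closed last.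
3. Quinone methide ⇐ diaryl ketone (C4=O) that already carries the lower chroman. The lower pyran ring is closed first by Mitsunobu etherification (O1′–C2′) after auxiliary-controlled benzylation (C3′–C4′, sets C3′).
4. Diaryl ketone with CH2CO2Me on C6c ⇐ insertion of 5-benzyloxy-3-methoxybenzyne into the Cα–C(=O) bond of the ring A aroylacetate: C6c–C3′ and C1c–C4 in one operation.
5. Aryne precursor from 5-bromovanillin (Dakin, retro-Brook, triflation); ketoester from 4′-benzyloxy-2′-hydroxyacetophenone; rings A, A′, B and C are bought as arenes.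

Key step: step 6

Remark: the aryne is released from the silyl triflate that has the triflate (not silicon) next to OMe. It gives the same 5-benzyloxy-3-methoxybenzyne and is made from 5-bromovanillin without regiochemical ambiguity, whereas ortho-bromination of 3-benzyloxy-5-methoxyphenol cannot tell its two ortho positions apart.
Remark: the ring A ortho oxygen is carried as an allyl ether instead of a MOM ether, because it must later be freed beside a benzhydrol that ionises in acid.
Remark: 4′-benzyloxy-2′-hydroxyacetophenone and 4-benzyloxy-2-hydroxybenzaldehyde are bought as such; each is also one selective 4-O-benzylation away from the dihydroxy compound.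
Remark: the sense of induction in step 22 is taken from the usual behaviour of diarylprolinol silyl ether enamines (attack anti to the diarylmethyl group, open synclinal transition state).

**Route**

Step 1
Reactants: 1 5-bromovanillin (3-bromo-4-hydroxy-5-methoxybenzaldehyde)
Product: 3 2-bromo-6-methoxybenzene-1,4-diol, via aryl formate 2 (not isolated)
Conditions: H2O2 (30 % aq.), NaOH (aq.), 0 °C to rt, N2; then HCl (aq.)
Reagents that add atoms: hydrogen peroxide, OO
Why: Dakin oxidation: hydroperoxide adds to the aldehyde para to the phenoxide, the electron-rich aryl group migrates to oxygen and formate 2 is saponified in the same pot, so the new hydroxyl group takes the place of the formyl group and the two oxygens stay distinguishable (one flanked by Br and OMe, one unhindered).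

Step 2
Reactants: 3 2-bromo-6-methoxybenzene-1,4-diol
Product: 7 4-hydroxy-2-methoxy-6-(trimethylsilyl)phenyl trifluoromethanesulfonate, via bis(silyl) ether 4 (not isolated), via lithium phenoxide 5 (not isolated), via silyl ether triflate 6 (not isolated)
Conditions: HN(SiMe3)2, THF, 65 °C, then evaporation; n-BuLi, THF, −100 to −78 °C; Tf2O, −100 to −78 °C; HCl (1 M aq.), THF, rt
Reagents that add atoms: hexamethyldisilazane, C[Si](C)(C)N[Si](C)(C)C; trifluoromethanesulfonic anhydride, O=S(=O)(OS(=O)(=O)C(F)(F)F)C(F)(F)F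
Why: Established one-pot route to ortho-silylaryl triflates (O-silylation, bromine–lithium exchange, retro-Brook 1,3-shift of silicon from oxygen to carbon, O-triflation): only the silyl ether next to the carbanion can migrate, so the remote silyl ether survives until dilute acid removes it, while the C–Si bond, meta to both donors, should resist protodesilylation.

Step 3
Reactants: 7 4-hydroxy-2-methoxy-6-(trimethylsilyl)phenyl trifluoromethanesulfonate
Product: 8 4-(benzyloxy)-2-methoxy-6-(trimethylsilyl)phenyl trifluoromethanesulfonate (aryne precursor)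
Conditions: BnBr, K2CO3, acetone, rt
Reagents that add atoms: benzyl bromide, BrCc1ccccc1
Why: Williamson etherification of the only free phenol; its phenoxide is meta to silicon and para to the triflate, so neither a Brook shift nor aryne release is expected under carbonate at room temperature.

Step 4
Reactants: 9 1-[4-(benzyloxy)-2-hydroxyphenyl]ethan-1-one
Product: 10 1-[4-(benzyloxy)-2-(prop-2-en-1-yloxy)phenyl]ethan-1-one
Conditions: allyl bromide, K2CO3, DMF, 60 °C
Reagents that add atoms: allyl bromide, C=CCBr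
Why: Williamson O-allylation of the chelated ortho phenol, which needs only gentle heating in DMF.

Step 5
Reactants: 10 1-[4-(benzyloxy)-2-(prop-2-en-1-yloxy)phenyl]ethan-1-one
Product: 11 methyl 3-[4-(benzyloxy)-2-(prop-2-en-1-yloxy)phenyl]-3-oxopropanoate (ring A aroylacetate)
Conditions: NaH, dimethyl carbonate, THF, reflux; then HCl (aq.)
Reagents that add atoms: dimethyl carbonate, COC(=O)OC
Why: Crossed Claisen condensation of the methyl ketone enolate with dimethyl carbonate, driven by deprotonation of the β-ketoester formed; with the ortho oxygen blocked no 4-hydroxycoumarin can arise.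

Step 6
Reactants: 8 4-(benzyloxy)-2-methoxy-6-(trimethylsilyl)phenyl trifluoromethanesulfonate; 11 methyl 3-[4-(benzyloxy)-2-(prop-2-en-1-yloxy)phenyl]-3-oxopropanoate
Product: 13 methyl 2-{5-(benzyloxy)-2-[4-(benzyloxy)-2-(prop-2-en-1-yloxy)benzoyl]-3-methoxyphenyl}acetate, via aryne 12 (not isolated)
Conditions: 8 (1.3 equiv), CsF (3 equiv), MeCN, 80 °C
Reagents that add atoms: none
Why: Fluoride removes the silyl group of 8 and triflate departs, giving aryne 12, whose triple bond lies between the former C–OTf carbon (next to OMe, future C1c) and the former C–Si carbon (future C6c). The caesium enolate of 11 adds through its α-carbon (future C3′) to C6c, because the inductively withdrawing methoxy group distorts the aryne and stabilises the aryl anion that develops at C1c. This anion closes onto the neighbouring ketone (4-exo-trig) to a benzocyclobutenoxide that fragments to the ester-stabilised carbanion, so the aroyl carbon (future C4, carrying ring A) ends on C1c; the four-membered ring is transient and no ring is kept. The closest known reaction type is the fluoride-induced acyl-alkylation of arynes with β-ketoesters, which is established for aryl ketoesters and for 3-alkoxyarynes. No stereocentre is formed. The only selectivity needed is the regiochemistry of the first addition, secured by the C2c methoxy group, while allyl and benzyl ethers are inert to CsF in MeCN.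

Step 7
Reactants: 13 methyl 2-{5-(benzyloxy)-2-[4-(benzyloxy)-2-(prop-2-en-1-yloxy)benzoyl]-3-methoxyphenyl}acetate
Product: 14 2-{5-(benzyloxy)-2-[4-(benzyloxy)-2-(prop-2-en-1-yloxy)benzoyl]-3-methoxyphenyl}acetic acid
Conditions: LiOH·H2O, THF/MeOH/H2O, rt; then HCl (aq.) to pH 3
Reagents that add atoms: lithium hydroxide, [Li+].[OH-]
Why: Saponification of an unhindered methyl ester; the diaryl ketone has no α-hydrogen and is too hindered and electron-rich to be attacked.

Step 8
Reactants: 14 2-{5-(benzyloxy)-2-[4-(benzyloxy)-2-(prop-2-en-1-yloxy)benzoyl]-3-methoxyphenyl}acetic acid; 15 (4R)-4-benzyl-1,3-oxazolidin-2-one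
Product: 17 (4R)-4-benzyl-3-(2-{5-(benzyloxy)-2-[4-(benzyloxy)-2-(prop-2-en-1-yloxy)benzoyl]-3-methoxyphenyl}acetyl)-1,3-oxazolidin-2-one, via mixed pivalic anhydride 16 (not isolated)
Conditions: PivCl, Et3N, THF, −20 °C; then LiCl, 15, rt
Reagents that add atoms: pivaloyl chloride, CC(C)(C)C(Cl)=O (its atoms stay in intermediate 16 only, none in 17)
Why: Acylation of the oxazolidinone by the mixed pivalic anhydride with LiCl/Et3N activation, the standard mild loading of arylacetic acids onto this auxiliary; the hindered ketone does not take part.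

Step 9
Reactants: 18 4-(benzyloxy)-2-hydroxybenzaldehyde
Product: 19 4-(benzyloxy)-2-(methoxymethoxy)benzaldehyde
Conditions: MOMCl, iPr2NEt, CH2Cl2, 0 °C to rt
Reagents that add atoms: chloromethyl methyl ether, COCCl
Why: O-Alkylation of the phenol with chloromethyl methyl ether gives the MOM acetal, chosen because it survives hydride and enolate chemistry and leaves with mild acid.

Step 10
Reactants: 19 4-(benzyloxy)-2-(methoxymethoxy)benzaldehyde
Product: 20 [4-(benzyloxy)-2-(methoxymethoxy)phenyl]methanol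
Conditions: NaBH4, MeOH, 0 °C
Reagents that add atoms: none
Why: Chemoselective borohydride reduction of the aldehyde.

Step 11
Reactants: 20 [4-(benzyloxy)-2-(methoxymethoxy)phenyl]methanol
Product: 21 4-(benzyloxy)-1-(bromomethyl)-2-(methoxymethoxy)benzene
Conditions: CBr4, PPh3, CH2Cl2, −10 °C; short silica pad; used at once
Reagents that add atoms: tetrabromomethane, BrC(Br)(Br)Br
Why: Appel bromination runs under neutral conditions that the MOM acetal tolerates, and immediate use avoids decomposition of the electron-rich benzylic bromide.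

Step 12
Reactants: 17 (4R)-4-benzyl-3-(2-{5-(benzyloxy)-2-[4-(benzyloxy)-2-(prop-2-en-1-yloxy)benzoyl]-3-methoxyphenyl}acetyl)-1,3-oxazolidin-2-one; 21 4-(benzyloxy)-1-(bromomethyl)-2-(methoxymethoxy)benzene
Product: 22 (4R)-4-benzyl-3-[(2R)-2-{5-(benzyloxy)-2-[4-(benzyloxy)-2-(prop-2-en-1-yloxy)benzoyl]-3-methoxyphenyl}-3-[4-(benzyloxy)-2-(methoxymethoxy)phenyl]propanoyl]-1,3-oxazolidin-2-one
Conditions: NaN(SiMe3)2, THF, −78 °C; then 21, −78 to −40 °C
Reagents that add atoms: none
Why: Evans alkylation: the chelated sodium Z-enolate is attacked by the benzylic bromide on the face away from the C4 benzyl group of the (R)-auxiliary, which sets the new centre (future C3′) as R.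

Step 13
Reactants: 22 (4R)-4-benzyl-3-[(2R)-2-{5-(benzyloxy)-2-[4-(benzyloxy)-2-(prop-2-en-1-yloxy)benzoyl]-3-methoxyphenyl}-3-[4-(benzyloxy)-2-(methoxymethoxy)phenyl]propanoyl]-1,3-oxazolidin-2-one
Product: 23 {4-(benzyloxy)-2-[(2R)-1-[4-(benzyloxy)-2-(methoxymethoxy)phenyl]-3-hydroxypropan-2-yl]-6-methoxyphenyl}[4-(benzyloxy)-2-(prop-2-en-1-yloxy)phenyl]methanone
Conditions: LiBH4, MeOH (1 equiv), Et2O/THF, 0 °C
Reagents that add atoms: none
Why: Reductive cleavage of the N-acyl oxazolidinone at the exocyclic carbonyl by LiBH4, which should be far faster than hydride addition to the tri-ortho-substituted, donor-conjugated diaryl ketone; the C3′ centre carries no acidic hydrogen after reduction and auxiliary 15 is recovered.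

Step 14
Reactants: 23 {4-(benzyloxy)-2-[(2R)-1-[4-(benzyloxy)-2-(methoxymethoxy)phenyl]-3-hydroxypropan-2-yl]-6-methoxyphenyl}[4-(benzyloxy)-2-(prop-2-en-1-yloxy)phenyl]methanone
Product: 24 {4-(benzyloxy)-2-[(2R)-1-[4-(benzyloxy)-2-hydroxyphenyl]-3-hydroxypropan-2-yl]-6-methoxyphenyl}[4-(benzyloxy)-2-(prop-2-en-1-yloxy)phenyl]methanone
Conditions: HCl (3 M aq.), THF/MeOH, 45 °C
Reagents that add atoms: none
Why: Acid-catalysed acetal exchange with methanol removes the MOM group; at the ketone oxidation level C4 cannot ionise, and allyl and benzyl ethers are stable.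

Step 15
Reactants: 24 {4-(benzyloxy)-2-[(2R)-1-[4-(benzyloxy)-2-hydroxyphenyl]-3-hydroxypropan-2-yl]-6-methoxyphenyl}[4-(benzyloxy)-2-(prop-2-en-1-yloxy)phenyl]methanone
Product: 25 {4-(benzyloxy)-2-[(3R)-7-(benzyloxy)-3,4-dihydro-2H-chromen-3-yl]-6-methoxyphenyl}[4-(benzyloxy)-2-(prop-2-en-1-yloxy)phenyl]methanone
Conditions: PPh3, DIAD, THF, 0 °C to rt
Reagents that add atoms: none
Why: Mitsunobu etherification: the phenol displaces the phosphonium-activated primary alcohol in a 6-exo-tet closure of the lower pyran ring (O1′–C2′), with C3′ not involved and so retained as R.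

Step 16
Reactants: 25 {4-(benzyloxy)-2-[(3R)-7-(benzyloxy)-3,4-dihydro-2H-chromen-3-yl]-6-methoxyphenyl}[4-(benzyloxy)-2-(prop-2-en-1-yloxy)phenyl]methanone
Product: 26 {4-(benzyloxy)-2-[(3R)-7-(benzyloxy)-3,4-dihydro-2H-chromen-3-yl]-6-methoxyphenyl}[4-(benzyloxy)-2-(prop-2-en-1-yloxy)phenyl]methanol (both carbinol epimers)
Conditions: LiAlH4, THF, 0 °C to rt
Reagents that add atoms: none
Why: Hydride reduction of the hindered diaryl ketone by the small, strong donor LiAlH4; the carbinol centre forms as a mixture that is irrelevant because C4 becomes trigonal again in step 22, and with the ortho oxygen still allylated no over-reduction through a quinone methide is possible.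

Step 17
Reactants: 26 {4-(benzyloxy)-2-[(3R)-7-(benzyloxy)-3,4-dihydro-2H-chromen-3-yl]-6-methoxyphenyl}[4-(benzyloxy)-2-(prop-2-en-1-yloxy)phenyl]methanol
Product: 27 5-(benzyloxy)-2-[{4-(benzyloxy)-2-[(3R)-7-(benzyloxy)-3,4-dihydro-2H-chromen-3-yl]-6-methoxyphenyl}(hydroxy)methyl]phenol (both carbinol epimers)
Conditions: Pd(PPh3)4 (5 mol %), morpholine, THF, rt
Reagents that add atoms: none
Why: Tsuji–Trost-type deallylation: zerovalent palladium ionises the aryl allyl ether and morpholine captures the allyl ligand, under non-acidic conditions in which the donor-rich benzhydrol does not ionise.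

Step 18
Reactants: 27 5-(benzyloxy)-2-[{4-(benzyloxy)-2-[(3R)-7-(benzyloxy)-3,4-dihydro-2H-chromen-3-yl]-6-methoxyphenyl}(hydroxy)methyl]phenol
Product: 28 5-(benzyloxy)-2-[{4-(benzyloxy)-2-[(3R)-7-(benzyloxy)-3,4-dihydro-2H-chromen-3-yl]-6-methoxyphenyl}(4-methylbenzenesulfonyl)methyl]phenol (both epimers, used crude)
Conditions: TolSO2Na, AcOH, CH2Cl2, rt
Reagents that add atoms: sodium 4-methylbenzenesulfinate, [Na+].[O-]S(=O)c1ccc(C)cc1
Why: SN1-type substitution: acetic acid ionises the benzhydrol, which is stabilised by four ortho/para oxygen donors, and the sulfinate captures the cation at sulfur to give the usual base-triggered ortho-quinone methide precursor.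

Step 19
Reactants: 29 2,3-dihydroxy-4-methoxybenzaldehyde
Product: 30 2,3-bis(benzyloxy)-4-methoxybenzaldehyde
Conditions: BnBr, K2CO3, DMF, 60 °C
Reagents that add atoms: benzyl bromide, BrCc1ccccc1
Why: Williamson bis-benzylation of the catechol hydroxyl groups.

Step 20
Reactants: 30 2,3-bis(benzyloxy)-4-methoxybenzaldehyde
Product: 31 2,3-bis(benzyloxy)-4-methoxy-1-(2-methoxyethenyl)benzene (E/Z mixture)
Conditions: MeOCH2PPh3Cl, KOtBu, THF, 0 °C to rt
Reagents that add atoms: (methoxymethyl)triphenylphosphonium chloride, [Cl-].COC[P+](c1ccccc1)(c1ccccc1)c1ccccc1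
Why: Wittig methoxymethylenation (one-carbon homologation) of the aldehyde.

Step 21
Reactants: 31 2,3-bis(benzyloxy)-4-methoxy-1-(2-methoxyethenyl)benzene
Product: 32 2-[2,3-bis(benzyloxy)-4-methoxyphenyl]acetaldehyde
Conditions: HCl (2 M aq.), THF, 50 °C; used at once
Reagents that add atoms: water, O
Why: Acid hydrolysis of the enol ether to the arylacetaldehyde, which is used at once because α-aryl aldehydes self-condense on storage.

Step 22
Reactants: 28 5-(benzyloxy)-2-[{4-(benzyloxy)-2-[(3R)-7-(benzyloxy)-3,4-dihydro-2H-chromen-3-yl]-6-methoxyphenyl}(4-methylbenzenesulfonyl)methyl]phenol; 32 2-[2,3-bis(benzyloxy)-4-methoxyphenyl]acetaldehyde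
Product: 34 (3R,4S)-7-(benzyloxy)-4-{4-(benzyloxy)-2-[(3R)-7-(benzyloxy)-3,4-dihydro-2H-chromen-3-yl]-6-methoxyphenyl}-3-[2,3-bis(benzyloxy)-4-methoxyphenyl]-3,4-dihydro-2H-chromen-2-ol (both C2 anomers), via ortho-quinone methide 33 (not isolated)
Conditions: 32 (2 equiv), (R)-α,α-diphenylprolinol trimethylsilyl ether (20 mol %), NaHCO3, CH2Cl2, 0 °C to rt
Reagents that add atoms: none
Why: Aminocatalytic formal [4+2] (enamine Michael addition to an ortho-quinone methide, then hemiacetalisation), a known reaction type for 2-(1-sulfonylalkyl)phenols: hydrogen carbonate releases 33, the (R)-catalyst blocks one face of the E-enamine of 32 so that C4 bonds to the Re face of the enamine carbon (C3 = R), the open synclinal transition state of enamine Michael additions places ring C anti to ring B (C4 = S, 3,4-trans), and any 3,4-cis lactol can drift to the trans isomer by epimerisation at C3 through the open hydroxy aldehyde.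

Step 23
Reactants: 34 (3R,4S)-7-(benzyloxy)-4-{4-(benzyloxy)-2-[(3R)-7-(benzyloxy)-3,4-dihydro-2H-chromen-3-yl]-6-methoxyphenyl}-3-[2,3-bis(benzyloxy)-4-methoxyphenyl]-3,4-dihydro-2H-chromen-2-ol
Product: 35 (3R,4S)-7-(benzyloxy)-4-{4-(benzyloxy)-2-[(3R)-7-(benzyloxy)-3,4-dihydro-2H-chromen-3-yl]-6-methoxyphenyl}-3-[2,3-bis(benzyloxy)-4-methoxyphenyl]-3,4-dihydro-2H-chromene
Conditions: Et3SiH, BF3·OEt2, CH2Cl2, −78 to −20 °C
Reagents that add atoms: none
Why: Ionic hydrogenation: BF3 ionises the lactol to the cyclic oxocarbenium ion and Et3SiH delivers hydride to C2, leaving C3 and C4 untouched (a reversible loss of H3 could only lead toward the trans isomer already present).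

Step 24
Reactants: 35 (3R,4S)-7-(benzyloxy)-4-{4-(benzyloxy)-2-[(3R)-7-(benzyloxy)-3,4-dihydro-2H-chromen-3-yl]-6-methoxyphenyl}-3-[2,3-bis(benzyloxy)-4-methoxyphenyl]-3,4-dihydro-2H-chromene
Product: 36 (3R,4S)-3-(2,3-dihydroxy-4-methoxyphenyl)-4-{4-hydroxy-2-[(3R)-7-hydroxy-3,4-dihydro-2H-chromen-3-yl]-6-methoxyphenyl}-3,4-dihydro-2H-chromen-7-ol (CNP0227211.1)
Conditions: H2 (1 atm), Pd/C (10 %), THF/MeOH, rt; work-up under argon
Reagents that add atoms: none
Why: Hydrogenolysis of the five benzyl ethers over palladium; the aryl–CH bonds at C3, C4 and C3′ and the alkyl aryl ether bonds of the pyran rings are not cleaved.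

**Compound list**

1 | 5-bromovanillin (3-bromo-4-hydroxy-5-methoxybenzaldehyde) | COc1cc(C=O)cc(Br)c1O | starting material
2 | 3-bromo-4-hydroxy-5-methoxyphenyl formate | COc1cc(OC=O)cc(Br)c1O | intermediate (not isolated)
3 | 2-bromo-6-methoxybenzene-1,4-diol | COc1cc(O)cc(Br)c1O | intermediate
4 | 1-bromo-3-methoxy-2,5-bis(trimethylsilyloxy)benzene | COc1cc(O[Si](C)(C)C)cc(Br)c1O[Si](C)(C)C | intermediate (not isolated)
5 | lithium 2-methoxy-6-(trimethylsilyl)-4-(trimethylsilyloxy)phenoxide | [Li+].COc1cc(O[Si](C)(C)C)cc([Si](C)(C)C)c1[O-] | intermediate (not isolated)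
6 | 2-methoxy-6-(trimethylsilyl)-4-(trimethylsilyloxy)phenyl trifluoromethanesulfonate | COc1cc(O[Si](C)(C)C)cc([Si](C)(C)C)c1OS(=O)(=O)C(F)(F)F | intermediate (not isolated)
7 | 4-hydroxy-2-methoxy-6-(trimethylsilyl)phenyl trifluoromethanesulfonate | COc1cc(O)cc([Si](C)(C)C)c1OS(=O)(=O)C(F)(F)F | intermediate
8 | 4-(benzyloxy)-2-methoxy-6-(trimethylsilyl)phenyl trifluoromethanesulfonate | COc1cc(OCc2ccccc2)cc([Si](C)(C)C)c1OS(=O)(=O)C(F)(F)F | intermediate
9 | 1-[4-(benzyloxy)-2-hydroxyphenyl]ethan-1-one | CC(=O)c1ccc(OCc2ccccc2)cc1O | starting material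
10 | 1-[4-(benzyloxy)-2-(prop-2-en-1-yloxy)phenyl]ethan-1-one | CC(=O)c1ccc(OCc2ccccc2)cc1OCC=C | intermediate
11 | methyl 3-[4-(benzyloxy)-2-(prop-2-en-1-yloxy)phenyl]-3-oxopropanoate | COC(=O)CC(=O)c1ccc(OCc2ccccc2)cc1OCC=C | intermediate
12 | 5-(benzyloxy)-3-methoxybenzyne (5-(benzyloxy)-3-methoxy-1,2-didehydrobenzene) | COC1=CC(OCc2ccccc2)=CC#C1 | intermediate (not isolated)
13 | methyl 2-{5-(benzyloxy)-2-[4-(benzyloxy)-2-(prop-2-en-1-yloxy)benzoyl]-3-methoxyphenyl}acetate | COC(=O)Cc1cc(OCc2ccccc2)cc(OC)c1C(=O)c1ccc(OCc2ccccc2)cc1OCC=C | intermediate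
14 | 2-{5-(benzyloxy)-2-[4-(benzyloxy)-2-(prop-2-en-1-yloxy)benzoyl]-3-methoxyphenyl}acetic acid | OC(=O)Cc1cc(OCc2ccccc2)cc(OC)c1C(=O)c1ccc(OCc2ccccc2)cc1OCC=C | intermediate
15 | (4R)-4-benzyl-1,3-oxazolidin-2-one | O=C1N[C@H](Cc2ccccc2)CO1 | starting material
16 | mixed anhydride of 14 with pivalic acid | CC(C)(C)C(=O)OC(=O)Cc1cc(OCc2ccccc2)cc(OC)c1C(=O)c1ccc(OCc2ccccc2)cc1OCC=C | intermediate (not isolated)
17 | (4R)-4-benzyl-3-(2-{5-(benzyloxy)-2-[4-(benzyloxy)-2-(prop-2-en-1-yloxy)benzoyl]-3-methoxyphenyl}acetyl)-1,3-oxazolidin-2-one | O=C(Cc1cc(OCc2ccccc2)cc(OC)c1C(=O)c1ccc(OCc2ccccc2)cc1OCC=C)N1[C@H](Cc2ccccc2)COC1=O | intermediate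
18 | 4-(benzyloxy)-2-hydroxybenzaldehyde | O=Cc1ccc(OCc2ccccc2)cc1O | starting material
19 | 4-(benzyloxy)-2-(methoxymethoxy)benzaldehyde | COCOc1cc(OCc2ccccc2)ccc1C=O | intermediate
20 | [4-(benzyloxy)-2-(methoxymethoxy)phenyl]methanol | COCOc1cc(OCc2ccccc2)ccc1CO | intermediate
21 | 4-(benzyloxy)-1-(bromomethyl)-2-(methoxymethoxy)benzene | COCOc1cc(OCc2ccccc2)ccc1CBr | intermediate
22 | (4R)-4-benzyl-3-[(2R)-2-{5-(benzyloxy)-2-[4-(benzyloxy)-2-(prop-2-en-1-yloxy)benzoyl]-3-methoxyphenyl}-3-[4-(benzyloxy)-2-(methoxymethoxy)phenyl]propanoyl]-1,3-oxazolidin-2-one | O=C([C@H](Cc1ccc(OCc2ccccc2)cc1OCOC)c1cc(OCc2ccccc2)cc(OC)c1C(=O)c1ccc(OCc2ccccc2)cc1OCC=C)N1[C@H](Cc2ccccc2)COC1=O | intermediate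
23 | {4-(benzyloxy)-2-[(2R)-1-[4-(benzyloxy)-2-(methoxymethoxy)phenyl]-3-hydroxypropan-2-yl]-6-methoxyphenyl}[4-(benzyloxy)-2-(prop-2-en-1-yloxy)phenyl]methanone | OC[C@H](Cc1ccc(OCc2ccccc2)cc1OCOC)c1cc(OCc2ccccc2)cc(OC)c1C(=O)c1ccc(OCc2ccccc2)cc1OCC=C | intermediate
24 | {4-(benzyloxy)-2-[(2R)-1-[4-(benzyloxy)-2-hydroxyphenyl]-3-hydroxypropan-2-yl]-6-methoxyphenyl}[4-(benzyloxy)-2-(prop-2-en-1-yloxy)phenyl]methanone | OC[C@H](Cc1ccc(OCc2ccccc2)cc1O)c1cc(OCc2ccccc2)cc(OC)c1C(=O)c1ccc(OCc2ccccc2)cc1OCC=C | intermediate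
25 | {4-(benzyloxy)-2-[(3R)-7-(benzyloxy)-3,4-dihydro-2H-chromen-3-yl]-6-methoxyphenyl}[4-(benzyloxy)-2-(prop-2-en-1-yloxy)phenyl]methanone | C=CCOc1cc(OCc2ccccc2)ccc1C(=O)c1c(OC)cc(OCc2ccccc2)cc1[C@@H]1COc2cc(OCc3ccccc3)ccc2C1 | intermediate
26 | {4-(benzyloxy)-2-[(3R)-7-(benzyloxy)-3,4-dihydro-2H-chromen-3-yl]-6-methoxyphenyl}[4-(benzyloxy)-2-(prop-2-en-1-yloxy)phenyl]methanol (carbinol epimers) | C=CCOc1cc(OCc2ccccc2)ccc1C(O)c1c(OC)cc(OCc2ccccc2)cc1[C@@H]1COc2cc(OCc3ccccc3)ccc2C1 | intermediate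
27 | 5-(benzyloxy)-2-[{4-(benzyloxy)-2-[(3R)-7-(benzyloxy)-3,4-dihydro-2H-chromen-3-yl]-6-methoxyphenyl}(hydroxy)methyl]phenol (carbinol epimers) | Oc1cc(OCc2ccccc2)ccc1C(O)c1c(OC)cc(OCc2ccccc2)cc1[C@@H]1COc2cc(OCc3ccccc3)ccc2C1 | intermediate
28 | 5-(benzyloxy)-2-[{4-(benzyloxy)-2-[(3R)-7-(benzyloxy)-3,4-dihydro-2H-chromen-3-yl]-6-methoxyphenyl}(4-methylbenzenesulfonyl)methyl]phenol (epimers) | Cc1ccc(S(=O)(=O)C(c2ccc(OCc3ccccc3)cc2O)c2c(OC)cc(OCc3ccccc3)cc2[C@@H]2COc3cc(OCc4ccccc4)ccc3C2)cc1 | intermediate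
29 | 2,3-dihydroxy-4-methoxybenzaldehyde | COc1ccc(C=O)c(O)c1O | starting material
30 | 2,3-bis(benzyloxy)-4-methoxybenzaldehyde | COc1ccc(C=O)c(OCc2ccccc2)c1OCc1ccccc1 | intermediate
31 | 2,3-bis(benzyloxy)-4-methoxy-1-(2-methoxyethenyl)benzene (E/Z mixture) | COC=Cc1ccc(OC)c(OCc2ccccc2)c1OCc1ccccc1 | intermediate
32 | 2-[2,3-bis(benzyloxy)-4-methoxyphenyl]acetaldehyde | COc1ccc(CC=O)c(OCc2ccccc2)c1OCc1ccccc1 | intermediate
33 | (6E)-3-(benzyloxy)-6-({4-(benzyloxy)-2-[(3R)-7-(benzyloxy)-3,4-dihydro-2H-chromen-3-yl]-6-methoxyphenyl}methylidene)cyclohexa-2,4-dien-1-one | O=C1C=C(OCc2ccccc2)C=C/C1=C\c1c(OC)cc(OCc2ccccc2)cc1[C@@H]1COc2cc(OCc3ccccc3)ccc2C1 | intermediate (not isolated)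
34 | (3R,4S)-7-(benzyloxy)-4-{4-(benzyloxy)-2-[(3R)-7-(benzyloxy)-3,4-dihydro-2H-chromen-3-yl]-6-methoxyphenyl}-3-[2,3-bis(benzyloxy)-4-methoxyphenyl]-3,4-dihydro-2H-chromen-2-ol (C2 anomers) | COc1ccc([C@@H]2C(O)Oc3cc(OCc4ccccc4)ccc3[C@H]2c2c(OC)cc(OCc3ccccc3)cc2[C@@H]2COc3cc(OCc4ccccc4)ccc3C2)c(OCc2ccccc2)c1OCc1ccccc1 | intermediate
35 | (3R,4S)-7-(benzyloxy)-4-{4-(benzyloxy)-2-[(3R)-7-(benzyloxy)-3,4-dihydro-2H-chromen-3-yl]-6-methoxyphenyl}-3-[2,3-bis(benzyloxy)-4-methoxyphenyl]-3,4-dihydro-2H-chromene | COc1ccc([C@@H]2COc3cc(OCc4ccccc4)ccc3[C@H]2c2c(OC)cc(OCc3ccccc3)cc2[C@@H]2COc3cc(OCc4ccccc4)ccc3C2)c(OCc2ccccc2)c1OCc1ccccc1 | intermediate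
36 | (3R,4S)-3-(2,3-dihydroxy-4-methoxyphenyl)-4-{4-hydroxy-2-[(3R)-7-hydroxy-3,4-dihydro-2H-chromen-3-yl]-6-methoxyphenyl}-3,4-dihydro-2H-chromen-7-ol (CNP0227211.1) | COc1ccc([C@@H]2COc3cc(O)ccc3[C@H]2c2c(OC)cc(O)cc2[C@@H]2COc3cc(O)ccc3C2)c(O)c1O | target

**Step count and risks**

Total step count: 24. Longest linear sequence: 16 steps (1, 2, 3, 6, 7, 8, 12 to 18, 22 to 24).

Steps most likely to fail:

Step 6 (aryne insertion). What may go wrong: the aryl anion formed after the first C–C bond may be protonated before it closes onto the donor-substituted, ortho-alkoxy ketone (arylation without acyl shift), or the product may be arylated a second time. Fallback: the ring A oxygen is no longer carried through the insertion but installed afterwards, so that the ketone is a better acceptor. Commercial 1-(2-fluoro-4-hydroxyphenyl)ethan-1-one is benzylated (BnBr, K2CO3) to 1-[4-(benzyloxy)-2-fluorophenyl]ethan-1-one F1 and carbomethoxylated (NaH, dimethyl carbonate) to methyl 3-[4-(benzyloxy)-2-fluorophenyl]-3-oxopropanoate F2. The fallback sets out from aryne precursor 8, which is combined with F2 under the conditions of step 6 to give methyl 2-{5-(benzyloxy)-2-[4-(benzyloxy)-2-fluorobenzoyl]-3-methoxyphenyl}acetate F3. Saponification (LiOH) gives 2-{5-(benzyloxy)-2-[4-(benzyloxy)-2-fluorobenzoyl]-3-methoxyphenyl}acetic acid F4. Nucleophilic aromatic substitution of the fluoride ortho to the ketone with sodium prop-2-en-1-olate (allyl alcohol, NaH, DMF, 60 °C) then returns the route at acid 14.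

Step 22 (formal [4+2]). What may go wrong: slow addition of the bulky enamine to a doubly ortho-substituted, donor-stabilised quinone methide; poor facial selectivity at C4 if the catalyst is mismatched with the C3′ centre; self-condensation of the arylacetaldehyde. Fallback: activation is moved from the nucleophile to the electrophile. The fallback sets out from ortho-hydroxybenzhydrol 27 (step 18 is then omitted) and the E isomer of enol ether 31. A chiral BINOL-derived phosphoric acid (3,3′-bis(2,4,6-triisopropylphenyl) type, 10 mol %, toluene, molecular sieves) dehydrates 27 to hydrogen-bonded 33 and directs an inverse-electron-demand hetero-Diels–Alder reaction with the enol ether (methoxy group endo, hence ring B exo and 3,4-trans). This should give (3R,4S)-7-(benzyloxy)-4-{4-(benzyloxy)-2-[(3R)-7-(benzyloxy)-3,4-dihydro-2H-chromen-3-yl]-6-methoxyphenyl}-3-[2,3-bis(benzyloxy)-4-methoxyphenyl]-2-methoxy-3,4-dihydro-2H-chromene F5. The antipode of the acid that leads to the (3R,4S) adduct is chosen after a trial with each, and a minor C4 epimer would be removed by chromatography at this stage. Reduction of the mixed acetal with Et3SiH/BF3·OEt2 returns the route at 35.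

Step 12 (auxiliary-controlled benzylation). What may go wrong: ionisation or self-condensation of the electron-rich benzylic bromide before it alkylates the hindered enolate, or epimerisation of the α-aryl imide on quench. Fallback: the ortho oxygen is taken out of the electrophile and the lower pyran ring is closed by C–O cross-coupling instead of a Mitsunobu reaction. Commercial 2-bromo-4-hydroxybenzaldehyde is benzylated to 4-(benzyloxy)-2-bromobenzaldehyde F6, reduced (NaBH4) to [4-(benzyloxy)-2-bromophenyl]methanol F7 and converted (PBr3) into the bench-stable 4-(benzyloxy)-2-bromo-1-(bromomethyl)benzene F8. The fallback sets out from imide 17, whose sodium enolate is alkylated with F8 as in step 12 to give (4R)-4-benzyl-3-[(2R)-2-{5-(benzyloxy)-2-[4-(benzyloxy)-2-(prop-2-en-1-yloxy)benzoyl]-3-methoxyphenyl}-3-[4-(benzyloxy)-2-bromophenyl]propanoyl]-1,3-oxazolidin-2-one F9. LiBH4 gives {4-(benzyloxy)-2-[(2R)-1-[4-(benzyloxy)-2-bromophenyl]-3-hydroxypropan-2-yl]-6-methoxyphenyl}[4-(benzyloxy)-2-(prop-2-en-1-yloxy)phenyl]methanone F10. Intramolecular Ullmann-type etherification (CuI, 1,10-phenanthroline, Cs2CO3, toluene, 110 °C) forms the O1′–C8a′ bond and returns the route at chroman 25; steps 13 to 15 are replaced.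

Further compounds
F1 | step 6 | 1-[4-(benzyloxy)-2-fluorophenyl]ethan-1-one | CC(=O)c1ccc(OCc2ccccc2)cc1F
F2 | step 6 | methyl 3-[4-(benzyloxy)-2-fluorophenyl]-3-oxopropanoate | COC(=O)CC(=O)c1ccc(OCc2ccccc2)cc1F
F3 | step 6 | methyl 2-{5-(benzyloxy)-2-[4-(benzyloxy)-2-fluorobenzoyl]-3-methoxyphenyl}acetate | COC(=O)Cc1cc(OCc2ccccc2)cc(OC)c1C(=O)c1ccc(OCc2ccccc2)cc1F
F4 | step 6 | 2-{5-(benzyloxy)-2-[4-(benzyloxy)-2-fluorobenzoyl]-3-methoxyphenyl}acetic acid | OC(=O)Cc1cc(OCc2ccccc2)cc(OC)c1C(=O)c1ccc(OCc2ccccc2)cc1F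
F5 | step 22 | (3R,4S)-7-(benzyloxy)-4-{4-(benzyloxy)-2-[(3R)-7-(benzyloxy)-3,4-dihydro-2H-chromen-3-yl]-6-methoxyphenyl}-3-[2,3-bis(benzyloxy)-4-methoxyphenyl]-2-methoxy-3,4-dihydro-2H-chromene (C2 epimers) | COc1ccc([C@@H]2C(OC)Oc3cc(OCc4ccccc4)ccc3[C@H]2c2c(OC)cc(OCc3ccccc3)cc2[C@@H]2COc3cc(OCc4ccccc4)ccc3C2)c(OCc2ccccc2)c1OCc1ccccc1
F6 | step 12 | 4-(benzyloxy)-2-bromobenzaldehyde | O=Cc1ccc(OCc2ccccc2)cc1Br
F7 | step 12 | [4-(benzyloxy)-2-bromophenyl]methanol | OCc1ccc(OCc2ccccc2)cc1Br
F8 | step 12 | 4-(benzyloxy)-2-bromo-1-(bromomethyl)benzene | BrCc1ccc(OCc2ccccc2)cc1Br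
F9 | step 12 | (4R)-4-benzyl-3-[(2R)-2-{5-(benzyloxy)-2-[4-(benzyloxy)-2-(prop-2-en-1-yloxy)benzoyl]-3-methoxyphenyl}-3-[4-(benzyloxy)-2-bromophenyl]propanoyl]-1,3-oxazolidin-2-one | O=C([C@H](Cc1ccc(OCc2ccccc2)cc1Br)c1cc(OCc2ccccc2)cc(OC)c1C(=O)c1ccc(OCc2ccccc2)cc1OCC=C)N1[C@H](Cc2ccccc2)COC1=O
F10 | step 12 | {4-(benzyloxy)-2-[(2R)-1-[4-(benzyloxy)-2-bromophenyl]-3-hydroxypropan-2-yl]-6-methoxyphenyl}[4-(benzyloxy)-2-(prop-2-en-1-yloxy)phenyl]methanone | OC[C@H](Cc1ccc(OCc2ccccc2)cc1Br)c1cc(OCc2ccccc2)cc(OC)c1C(=O)c1ccc(OCc2ccccc2)cc1OCC=C
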